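Read the flask at 5.0 min and ask first whether D can serve both X and J.

| flask | X | J | D | E | Q | remark | time |
|---|---|---|---|---|---|---|---|
| eta | 0.033 M | 0.033 M | 0.195 M | 65 µM | 0.16 mM | run made earlier |  |
| delta | 0.049 M | 0.049 M | 0.195 M | 65 µM | 0.16 mM | run made earlier |  |
| flask | 0.065 M | 0.065 M | 0.195 M | 65 µM | 0.16 mM |  | 5.0 min |

- eta (time / min: G / %, L / %): 0.833: 39.7, 32.6; 1.50: 46.8, 41.7; 2.50: 48.7, 47.7; 3.00: 48.8, 48.7; 4.00: 49.3, 49.6; 5.00: 49.8, 50.9
- delta (time / min: G / %, L / %): 0.417: 27.3, 20.7; 0.667: 35.3, 27.9; 1.00: 40.8, 33.1; 2.00: 46.7, 44.0; 3.00: 48.2, 47.3; 5.00: 48.5, 49.9

(each reading ± 0.5 percentage points)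

- G and L together, in percent of the X and J charged together, at 5.0 min
- excess of G over L in the product at 5.0 min
- whether the exchange between X and J keeps pace with the reaction: how far the product's excess at 5.0 min gets from its value without exchange to its value with instant exchange (above 80% keeps pace, below 20% hardly takes part, else lags behind)

- E is single-handed; X and J are mirror images of each other, charged as a racemate, each of them at the stated concentration
- the analysis behind the earlier runs scatters by 0.5 percentage points, standard deviation
- an excess is the difference of the two amounts in percent of their sum
- an excess is below zero if the other one leads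

Write the balance of D, taking one D for each X or J that reacts. Call the moles of D charged per mole of X and J together the cover: 1.50 in this flask. With the cover above one, X and J together are the limiting reagent, and D stops at a floor of 33.3% of its charge. The cover was 2.95 in the eta run and 1.99 in the delta run, and there G and L ended at 49.8% and 50.9%, and 48.5% and 49.9%. So expect this flask to end with both products level and the excess near zero.

But 5.0 min may be too early, because J is the slower enantiomer. The first delta reading gives a pseudo-first-order constant for J of 1.28 /min. With D held at its floor for the whole time, 11.9% of the J stays. That is too gloomy, since D starts above its floor. The surplus lasts about one lifetime of J, which adds 0.667 to the exponent and leaves 6.06% of the J. Counting X as fully reacted, my reckoning is a yield of 97.0% and an excess of 3.13%.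

Exchange could still feed J into G. The same reading gives a selectivity factor of 1.48, so with X and J kept equal by instant exchange, the product would carry an excess of about 19.4% as it forms. Yet G stays at 49.8% and 48.5% in the two runs, so take the exchange as hardly taking part.

The forecast, with a smaller excess than mine, says 98.1%, 1.3% and hardly takes part, holding that “The runs look like plain kinetic resolution”.

The flask gives 97.9%, −0.410% and hardly takes part: the exchange gets 3.8% of the way and moves the shown readings by 0.27 of the scatter.

    2 Q ⇌ Z, settled at all times (K = 40000 /M)
    D + E + X → E + G (k = 3000 /M²/s)
    X + Q ⇌ J + Q, rate k3*[Q]*[X] forward; the back reaction follows from the equilibrium constant (k = 7.50 /M/s)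
    D + E + J → E + L (k = 1900 /M²/s)
    G ⇌ L (k = 0.00140 /s)

D stands at 35% of its charge at 5.00 min, just above the floor. The largest single effect is the reaction of D with J: without it the excess is 48.9%, not −0.410%. Now charge 0.078 M of D instead: the cover is 0.600, so D is limiting and the yield stops near 60.0%. That flask gives 57.7%, with an excess of 7.15% and 3.8% of its D left.

(The readings are calculated with constants of no real substance.)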